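**Plan**
- Numbering is that of the daucane skeleton: C1 quaternary ring-fusion carbon with the angular methyl, C2, C3, C4 isopropyl carbinol, C5 ring-fusion CH, C6 aroyloxy carbon, C7, C8=C9 alkene, C10 tigloyloxy carbon.
- Retrosynthesis: cut the two esters (O10, O6), then the C8 methyl and C8=C9 (enone chemistry of a C10 ketone), then the C4–isopropyl bond (C4 ketone). The resulting cis-fused 4,10-diketone is cut at C2–C3 and C1–C5 in one operation.
- Enabling feature: the C10 oxygen sits next to the quaternary ring-fusion carbon C1, which is where a pinacol shift ends, and C3 is flanked by the oxygenated C4, which allows an acyl thionium electrophile. Both rings can therefore come from a 1-isopropenylcyclohexanol: Prins attack of C2 on C3, then migration of C5 from C10 to C1.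
- Forward: the six-membered ring comes first (cyclohexenone, three-component coupling). The key step turns it into the cycloheptanone while closing the cyclopentanone. C4, C8, C10 and the esters follow.
- Stereochemistry: C6 by catalyst-controlled silyl conjugate addition (silicon is a masked hydroxyl, oxidised with retention); C5 by anti aldol trapping; C1 by the suprafacial 1,2-shift (cis fusion); C4 by convex-face organocerium addition; C10 by hydroxyl-directed hydride delivery.

Key step: step 6

Remark: the SMILES is read as the tiglate (E ester) of a cis-fused hydroazulene (H5 and the C1 methyl on the same face); bicyclic compounds are named on the hydroazulene skeleton with daucane locants. Centres formed as mixtures and removed later (side-chain carbinol of 5, 6 and 7, C3 of 14, C8 of 22) are left undefined in the SMILES.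

**Step 1**
Reactants: 1 cyclohex-2-en-1-one; 2 dimethyl(phenyl)silylboronic acid pinacol ester; 3 acetaldehyde
Product: 6 (2S,3S)-3-[dimethyl(phenyl)silyl]-2-(1-hydroxyethyl)cyclohexan-1-one (carbinol epimers), via boron enolate 4 (not isolated), via boron aldolate 5 (not isolated)
Conditions: CuCl (cat.), chiral imidazolinium salt (NHC precursor, enantiomer giving the 3S silyl centre), NaOtBu (cat.), THF, −78 °C; then 3, −78 → −30 °C; aq. NH4Cl
Reagents that add atoms: none
Why: Copper-catalysed enantioselective conjugate silyl transfer fixes the silyl-bearing carbon (later C6) and leaves the O-boron enolate 4, which should add to acetaldehyde on the face anti to the bulky silyl group, placing the side chain at the later C5 trans to silicon (silylative aldol three-component coupling).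

**Step 2**
Reactants: 6 (2S,3S)-3-[dimethyl(phenyl)silyl]-2-(1-hydroxyethyl)cyclohexan-1-one
Product: 7 (1S,2S,3S)-3-[dimethyl(phenyl)silyl]-2-(1-hydroxyethyl)-1-(prop-1-en-2-yl)cyclohexan-1-ol
Conditions: CH2=C(CH3)MgBr (3.5 equiv), CeCl3 (3.5 equiv), THF, −78 °C; aq. NH4Cl
Reagents that add atoms: isopropenylmagnesium bromide, C=C(C)[Mg]Br
Why: The weakly basic organocerium reagent should add to the enolisable β-hydroxy ketone without retro-aldol cleavage and attack equatorially, trans to the side chain, so that isopropenyl and side chain become trans-diequatorial as the chair transition state of step 6 requires (organocerium 1,2-addition).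

**Step 3**
Reactants: 7 (1S,2S,3S)-3-[dimethyl(phenyl)silyl]-2-(1-hydroxyethyl)-1-(prop-1-en-2-yl)cyclohexan-1-ol
Product: 8 1-[(1R,2S,6S)-2-[dimethyl(phenyl)silyl]-6-hydroxy-6-(prop-1-en-2-yl)cyclohexyl]ethan-1-one
Conditions: Dess–Martin periodinane, pyridine, CH2Cl2, 0 °C → rt
Reagents that add atoms: none
Why: Dess–Martin oxidation converts the secondary carbinol into the methyl ketone and cannot touch the tertiary allylic alcohol, so both carbinol epimers converge on one ketone.

**Step 4**
Reactants: 8 1-[(1R,2S,6S)-2-[dimethyl(phenyl)silyl]-6-hydroxy-6-(prop-1-en-2-yl)cyclohexyl]ethan-1-one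
Product: 9 1-[(1R,2S,6S)-2-[dimethyl(phenyl)silyl]-6-(prop-1-en-2-yl)-6-(triethylsilyloxy)cyclohexyl]ethan-1-one
Conditions: Et3SiOTf, 2,6-lutidine, CH2Cl2, −78 → 0 °C
Reagents that add atoms: triethylsilyl trifluoromethanesulfonate, CC[Si](CC)(CC)OS(=O)(=O)C(F)(F)F
Why: Silylation of the tertiary alcohol with the silyl triflate blocks retro-aldol cleavage in the basic step 5 and installs the group that drives the pinacol shift in step 6 (silyl ether formation).

**Step 5**
Reactants: 9 1-[(1R,2S,6S)-2-[dimethyl(phenyl)silyl]-6-(prop-1-en-2-yl)-6-(triethylsilyloxy)cyclohexyl]ethan-1-one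
Product: 11 1-[(1R,2S,6S)-2-[dimethyl(phenyl)silyl]-6-(prop-1-en-2-yl)-6-(triethylsilyloxy)cyclohexyl]-2,2-bis(methylthio)ethan-1-one, via methylthio ketone 10 (not isolated)
Conditions: LiN(SiMe3)2 (2.5 equiv), THF, −78 °C; MeSO2SMe (2.1 equiv), −78 → 0 °C; aq. NH4Cl
Reagents that add atoms: S-methyl methanethiosulfonate, CS(=O)(=O)SC
Why: Kinetic deprotonation should occur at the methyl group, and the first sulfenylation makes C3 the most acidic position, so the second equivalent of base and thiosulfonate places the second methylthio group on the same carbon (enolate bis-sulfenylation).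

**Step 6**
Reactants: 11 1-[(1R,2S,6S)-2-[dimethyl(phenyl)silyl]-6-(prop-1-en-2-yl)-6-(triethylsilyloxy)cyclohexyl]-2,2-bis(methylthio)ethan-1-one
Product: 14 cis-fused (1R,5R,6S)-6-[dimethyl(phenyl)silyl]-1-methyl-3-(methylthio)hydroazulene-4,10-dione (daucane locants; C3 epimers), via thionium ion 12 (not isolated), via tertiary carbocation 13 (not isolated)
Conditions: dimethyl(methylthio)sulfonium tetrafluoroborate (1.5 equiv), CH2Cl2, −45 → 0 °C; aq. NaHCO3
Reagents that add atoms: none
Why: The sulfonium salt methylthiolates one sulfur of the dithioacetal and dimethyl disulfide leaves, giving the α-acyl thionium ion 12; its C3 is attacked by the terminal alkene carbon C2 (6-endo for the alkene, exo for C=S+, chair transition state with the two ring appendages trans-diequatorial), which forms C2–C3 and the tertiary cation 13 at C1. The silyloxy carbon C10 then pushes the ring bond C10–C5 onto C1 (pinacol 1,2-shift), which forms C1–C5, contracts the new six-membered ring to the cyclopentanone, enlarges the cyclohexane to the cycloheptanone by one carbon and releases the silyl group. The closest known reaction type is the thionium-ion-initiated Prins cyclisation–pinacol rearrangement (ring-enlarging cyclopentane annulation) of 1-alkenyl-2-(thioacetal-alkyl)cycloalkanol silyl ethers, which gives cis-fused hydroazulenones. C5 migrates with retention and suprafacially to the face of C1 on which it already lies in the chair, so the new quaternary centre C1 should carry its methyl cis to H5 (cis ring fusion); C6 is untouched and the C3 mixture is erased in step 7. The step needs Markovnikov attack through C2, secured by the 1,1-disubstituted alkene, which puts the charge on tertiary C1. It also needs migration of C5 instead of C9, secured stereoelectronically: in the chair cation the ring bond C10–C5 is nearly parallel to the empty p orbital at C1 while the equatorial C10–C9 bond lies in its nodal plane, and the β-silicon on C6 raises the migratory aptitude of C5.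

**Step 7**
Reactants: 14 cis-fused (1R,5R,6S)-6-[dimethyl(phenyl)silyl]-1-methyl-3-(methylthio)hydroazulene-4,10-dione
Product: 15 cis-fused (1R,5R,6S)-6-[dimethyl(phenyl)silyl]-1-methylhydroazulene-4,10-dione (daucane locants)
Conditions: SmI2 (2.5 equiv), THF/MeOH, −78 °C
Reagents that add atoms: none
Why: SmI2 should reduce the α-(methylthio) ketone selectively by electron transfer to the C4 carbonyl and loss of thiolate, and methanol protonates the samarium enolate at C3, so C5 is not epimerised and the isolated C10 ketone is left alone (reductive α-desulfurisation).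

**Step 8**
Reactants: 15 cis-fused (1R,5R,6S)-6-[dimethyl(phenyl)silyl]-1-methylhydroazulene-4,10-dione
Product: 16 (1R,4R,5R,6S)-6-[dimethyl(phenyl)silyl]-4-hydroxy-4-isopropyl-1-methylhydroazulen-10-one (daucane locants)
Conditions: i-PrMgCl (1.5 equiv), CeCl3 (1.5 equiv), THF, −78 °C; aq. NH4Cl
Reagents that add atoms: isopropylmagnesium chloride, CC(C)[Mg]Cl
Why: The organocerium reagent should add to the less hindered cyclopentanone (the C10 ketone is flanked by quaternary C1) from the convex face of the cis-fused bicycle, the face of H5 and the angular methyl, because the concave face is blocked by the C5–C6 bond and its silyl group; this sets C4 with the hydroxyl cis to C6 (organocerium 1,2-addition).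

**Step 9**
Reactants: 16 (1R,4R,5R,6S)-6-[dimethyl(phenyl)silyl]-4-hydroxy-4-isopropyl-1-methylhydroazulen-10-one
Product: 17 (1R,4R,5S,6S)-4,6-dihydroxy-4-isopropyl-1-methylhydroazulen-10-one (daucane locants)
Conditions: KBr, AcOOH, NaOAc, AcOH, rt
Reagents that add atoms: peracetic acid, CC(=O)OO
Why: Fleming–Tamao oxidation: bromodesilylation of the phenyl group followed by peracid-induced migration of C6 from silicon to oxygen should replace the silyl group by hydroxyl with retention at C6.

**Step 10**
Reactants: 17 (1R,4R,5S,6S)-4,6-dihydroxy-4-isopropyl-1-methylhydroazulen-10-one; 18 4-(tert-butyldimethylsilyloxy)benzoic acid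
Product: 20 (1R,4R,5S,6S)-4-hydroxy-4-isopropyl-1-methyl-10-oxohydroazulen-6-yl 4-(tert-butyldimethylsilyloxy)benzoate, via O-acylisourea 19 (not isolated)
Conditions: EDC, DMAP, CH2Cl2, rt
Reagents that add atoms: none
Why: Carbodiimide/DMAP (Steglich) esterification should acylate only the secondary C6 hydroxyl, the tertiary C4 hydroxyl being too hindered.

**Step 11**
Reactants: 20 (1R,4R,5S,6S)-4-hydroxy-4-isopropyl-1-methyl-10-oxohydroazulen-6-yl 4-(tert-butyldimethylsilyloxy)benzoate
Product: 21 (1R,4R,5S,6S)-4-hydroxy-4-isopropyl-1-methyl-10-oxohydroazul-8-en-6-yl 4-(tert-butyldimethylsilyloxy)benzoate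
Conditions: IBX (1.5 equiv), DMSO, 70 °C
Reagents that add atoms: none
Why: IBX dehydrogenates the ketone through its enol, and because C1 is quaternary only C9 carries α-hydrogens, so the double bond can form only between C8 and C9 (IBX dehydrogenation).

**Step 12**
Reactants: 21 (1R,4R,5S,6S)-4-hydroxy-4-isopropyl-1-methyl-10-oxohydroazul-8-en-6-yl 4-(tert-butyldimethylsilyloxy)benzoate
Product: 22 (1R,4R,5S,6S)-4-hydroxy-4-isopropyl-1,8-dimethyl-10-oxohydroazulen-6-yl 4-(tert-butyldimethylsilyloxy)benzoate (C8 epimers)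
Conditions: Me2CuLi (from MeLi and CuI, 3 equiv), Et2O, −78 → −40 °C; aq. NH4Cl
Reagents that add atoms: lithium dimethylcuprate, [Li+].C[Cu-]C
Why: The Gilman cuprate should add in 1,4-fashion to the enone and leave the aryl ester and silyl ether untouched; the new C8 centre is removed in step 13 (conjugate addition).

**Step 13**
Reactants: 22 (1R,4R,5S,6S)-4-hydroxy-4-isopropyl-1,8-dimethyl-10-oxohydroazulen-6-yl 4-(tert-butyldimethylsilyloxy)benzoate
Product: 23 (1R,4R,5S,6S)-4-hydroxy-4-isopropyl-1,8-dimethyl-10-oxohydroazul-8-en-6-yl 4-(tert-butyldimethylsilyloxy)benzoate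
Conditions: IBX (2 equiv), DMSO, 75 °C
Reagents that add atoms: none
Why: A second IBX dehydrogenation, again possible only towards C9, should give the β-methyl enone of the target.

**Step 14**
Reactants: 23 (1R,4R,5S,6S)-4-hydroxy-4-isopropyl-1,8-dimethyl-10-oxohydroazul-8-en-6-yl 4-(tert-butyldimethylsilyloxy)benzoate
Product: 24 (1R,4R,5S,6S,10R)-4,10-dihydroxy-4-isopropyl-1,8-dimethylhydroazul-8-en-6-yl 4-(tert-butyldimethylsilyloxy)benzoate
Conditions: Me4NBH(OAc)3, MeCN/AcOH, −30 °C
Reagents that add atoms: none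
Why: Hydroxyl-directed (Evans–Saksena) reduction: the C4 hydroxyl lies on the concave face over the seven-membered ring, exchanges an acetate on boron and should deliver hydride internally to the face of C10 syn to C2, so the new hydroxyl ends up cis to the angular methyl (10R); the enone is reduced in 1,2-fashion and the esters are left alone.

**Step 15**
Reactants: 24 (1R,4R,5S,6S,10R)-4,10-dihydroxy-4-isopropyl-1,8-dimethylhydroazul-8-en-6-yl 4-(tert-butyldimethylsilyloxy)benzoate; 25 tiglic acid
Product: 27 (1R,4R,5S,6S,10R)-4-hydroxy-4-isopropyl-1,8-dimethyl-10-[(E)-2-methylbut-2-enoyloxy]hydroazul-8-en-6-yl 4-(tert-butyldimethylsilyloxy)benzoate, via mixed anhydride 26 (not isolated)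
Conditions: 2,4,6-trichlorobenzoyl chloride, Et3N, toluene, rt; then 24, DMAP, 60 °C
Reagents that add atoms: none
Why: Yamaguchi esterification through the mixed anhydride should acylate the hindered secondary allylic alcohol without E/Z isomerisation of the tiglate, while the tertiary hydroxyl does not react.

**Step 16**
Reactants: 27 (1R,4R,5S,6S,10R)-4-hydroxy-4-isopropyl-1,8-dimethyl-10-[(E)-2-methylbut-2-enoyloxy]hydroazul-8-en-6-yl 4-(tert-butyldimethylsilyloxy)benzoate
Product: 28 (1R,4R,5S,6S,10R)-4-hydroxy-4-isopropyl-1,8-dimethyl-10-[(E)-2-methylbut-2-enoyloxy]hydroazul-8-en-6-yl 4-hydroxybenzoate (target)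
Conditions: Bu4NF, AcOH, THF, 0 °C
Reagents that add atoms: none
Why: Buffered fluoride should remove the phenolic silyl ether at 0 °C without touching the two esters or the tertiary alcohol (desilylation).

**Compound list**
1 | cyclohex-2-en-1-one | O=C1C=CCCC1 | starting material
2 | dimethyl(phenyl)silylboronic acid pinacol ester | CC1(C)OB(OC1(C)C)[Si](C)(C)c1ccccc1 | starting material
3 | acetaldehyde | CC=O | starting material
4 | boron enolate: (S)-3-[dimethyl(phenyl)silyl]cyclohex-1-en-1-yl pinacol borate | CC1(C)OB(OC2=C[C@@H]([Si](C)(C)c3ccccc3)CCC2)OC1(C)C | intermediate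
5 | boron aldolate of 6 (O-pinacolboryl) | O=C1CCC[C@H]([Si](C)(C)c2ccccc2)[C@H]1C(C)OB1OC(C)(C)C(C)(C)O1 | intermediate
6 | (2S,3S)-3-[dimethyl(phenyl)silyl]-2-(1-hydroxyethyl)cyclohexan-1-one | O=C1CCC[C@H]([Si](C)(C)c2ccccc2)[C@H]1C(C)O | intermediate
7 | (1S,2S,3S)-3-[dimethyl(phenyl)silyl]-2-(1-hydroxyethyl)-1-(prop-1-en-2-yl)cyclohexan-1-ol | C=C(C)[C@]1(O)CCC[C@H]([Si](C)(C)c2ccccc2)[C@H]1C(C)O | intermediate
8 | 1-[(1R,2S,6S)-2-[dimethyl(phenyl)silyl]-6-hydroxy-6-(prop-1-en-2-yl)cyclohexyl]ethan-1-one | C=C(C)[C@]1(O)CCC[C@H]([Si](C)(C)c2ccccc2)[C@H]1C(C)=O | intermediate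
9 | 1-[(1R,2S,6S)-2-[dimethyl(phenyl)silyl]-6-(prop-1-en-2-yl)-6-(triethylsilyloxy)cyclohexyl]ethan-1-one | C=C(C)[C@]1(O[Si](CC)(CC)CC)CCC[C@H]([Si](C)(C)c2ccccc2)[C@H]1C(C)=O | intermediate
10 | 2-(methylthio) ketone from 9 | C=C(C)[C@]1(O[Si](CC)(CC)CC)CCC[C@H]([Si](C)(C)c2ccccc2)[C@H]1C(=O)CSC | intermediate
11 | 1-[(1R,2S,6S)-2-[dimethyl(phenyl)silyl]-6-(prop-1-en-2-yl)-6-(triethylsilyloxy)cyclohexyl]-2,2-bis(methylthio)ethan-1-one | C=C(C)[C@]1(O[Si](CC)(CC)CC)CCC[C@H]([Si](C)(C)c2ccccc2)[C@H]1C(=O)C(SC)SC | intermediate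
12 | α-acyl thionium tetrafluoroborate from 11 | C=C(C)[C@]1(O[Si](CC)(CC)CC)CCC[C@H]([Si](C)(C)c2ccccc2)[C@H]1C(=O)C=[S+]C.F[B-](F)(F)F | intermediate
13 | trans-fused bicyclic tertiary carbocation at C1 (tetrafluoroborate) | C3[C+](C)[C@]1(O[Si](CC)(CC)CC)CCC[C@H]([Si](C)(C)c2ccccc2)[C@H]1C(=O)C3SC.F[B-](F)(F)F | intermediate
14 | cis-fused (1R,5R,6S)-6-[dimethyl(phenyl)silyl]-1-methyl-3-(methylthio)hydroazulene-4,10-dione | O=C1CCC[C@H]([Si](C)(C)c3ccccc3)[C@@H]2[C@@]1(C)CC(SC)C2=O | intermediate
15 | cis-fused (1R,5R,6S)-6-[dimethyl(phenyl)silyl]-1-methylhydroazulene-4,10-dione | O=C1CCC[C@H]([Si](C)(C)c3ccccc3)[C@@H]2[C@@]1(C)CCC2=O | intermediate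
16 | (1R,4R,5R,6S)-6-[dimethyl(phenyl)silyl]-4-hydroxy-4-isopropyl-1-methylhydroazulen-10-one | O=C1CCC[C@H]([Si](C)(C)c3ccccc3)[C@@H]2[C@@]1(C)CC[C@@]2(O)C(C)C | intermediate
17 | (1R,4R,5S,6S)-4,6-dihydroxy-4-isopropyl-1-methylhydroazulen-10-one | O=C1CCC[C@H](O)[C@@H]2[C@@]1(C)CC[C@@]2(O)C(C)C | intermediate
18 | 4-(tert-butyldimethylsilyloxy)benzoic acid | OC(=O)c1ccc(O[Si](C)(C)C(C)(C)C)cc1 | starting material
19 | O-acylisourea of 18 with EDC | CCN=C(NCCCN(C)C)OC(=O)c1ccc(O[Si](C)(C)C(C)(C)C)cc1 | intermediate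
20 | (1R,4R,5S,6S)-4-hydroxy-4-isopropyl-1-methyl-10-oxohydroazulen-6-yl 4-(tert-butyldimethylsilyloxy)benzoate | O=C1CCC[C@H](OC(=O)c3ccc(O[Si](C)(C)C(C)(C)C)cc3)[C@@H]2[C@@]1(C)CC[C@@]2(O)C(C)C | intermediate
21 | (1R,4R,5S,6S)-4-hydroxy-4-isopropyl-1-methyl-10-oxohydroazul-8-en-6-yl 4-(tert-butyldimethylsilyloxy)benzoate | O=C1C=CC[C@H](OC(=O)c3ccc(O[Si](C)(C)C(C)(C)C)cc3)[C@@H]2[C@@]1(C)CC[C@@]2(O)C(C)C | intermediate
22 | (1R,4R,5S,6S)-4-hydroxy-4-isopropyl-1,8-dimethyl-10-oxohydroazulen-6-yl 4-(tert-butyldimethylsilyloxy)benzoate (C8 epimers) | O=C1CC(C)C[C@H](OC(=O)c3ccc(O[Si](C)(C)C(C)(C)C)cc3)[C@@H]2[C@@]1(C)CC[C@@]2(O)C(C)C | intermediate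
23 | (1R,4R,5S,6S)-4-hydroxy-4-isopropyl-1,8-dimethyl-10-oxohydroazul-8-en-6-yl 4-(tert-butyldimethylsilyloxy)benzoate | O=C1C=C(C)C[C@H](OC(=O)c3ccc(O[Si](C)(C)C(C)(C)C)cc3)[C@@H]2[C@@]1(C)CC[C@@]2(O)C(C)C | intermediate
24 | (1R,4R,5S,6S,10R)-4,10-dihydroxy-4-isopropyl-1,8-dimethylhydroazul-8-en-6-yl 4-(tert-butyldimethylsilyloxy)benzoate | O[C@@H]1C=C(C)C[C@H](OC(=O)c3ccc(O[Si](C)(C)C(C)(C)C)cc3)[C@@H]2[C@@]1(C)CC[C@@]2(O)C(C)C | intermediate
25 | tiglic acid, (E)-2-methylbut-2-enoic acid | C/C=C(\C)C(O)=O | starting material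
26 | tiglic 2,4,6-trichlorobenzoic mixed anhydride | C/C=C(\C)C(=O)OC(=O)c1c(Cl)cc(Cl)cc1Cl | intermediate
27 | silyl-protected target: 10-tiglate 6-[4-(tert-butyldimethylsilyloxy)benzoate] | C/C=C(\C)C(=O)O[C@@H]1C=C(C)C[C@H](OC(=O)c3ccc(O[Si](C)(C)C(C)(C)C)cc3)[C@@H]2[C@@]1(C)CC[C@@]2(O)C(C)C | intermediate
28 | (1R,4R,5S,6S,10R)-4-hydroxy-4-isopropyl-1,8-dimethyl-10-[(E)-2-methylbut-2-enoyloxy]hydroazul-8-en-6-yl 4-hydroxybenzoate | C/C=C(\C)C(=O)O[C@@H]1C=C(C)C[C@H](OC(=O)c2ccc(O)cc2)[C@@H]2[C@@]1(C)CC[C@@]2(O)C(C)C | target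

**Step count and risks**
Total: 16 steps. Longest linear sequence: 16 steps (1 → 28).

Most likely to fail:

1. Step 6. The carbonyl-destabilised thionium ion may form too slowly, so that the tertiary allylic silyl ether ionises first, or the C1 cation may lose a proton before the electron-poor C5 migrates. The fallback lowers the oxidation level at C4 so that an ordinary thionium ion is used, as in the closest precedent. It sets out from 11: NaBH4 in MeOH should give the carbinol F1, and TBSOTf/2,6-lutidine the silyl ether F2. The same sulfonium salt should then trigger the Prins–pinacol sequence to the bicyclic ketone F3. Bu4NF should free the alcohol F4, and Swern oxidation returns the route to 14 (both C4 epimers converge).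

2. Step 8. The hindered, enolisable cyclopentanone may be enolised or reduced by β-hydride transfer from the secondary organometallic instead of undergoing addition. The fallback sets out from 15: isopropenylcerium dichloride (isopropenylmagnesium bromide, CeCl3, THF, −78 °C), a smaller nucleophile without β-hydrogens, should give the isopropenyl carbinol F5 by the same convex-face attack. Hydrogenation of its 1,1-disubstituted alkene (H2, PtO2, EtOAc) comes back to 16.

3. Step 14. Internal hydride delivery through the tertiary C4 hydroxyl may be too slow, so that external hydride attacks C10 from the convex face and gives the wrong C10 epimer. The fallback sets out from 23: NaBH4 with CeCl3 in MeOH at −78 °C (Luche reduction) should give the 10-epi alcohol F6. A Mitsunobu esterification with tiglic acid 25 (PPh3, diisopropyl azodicarboxylate, toluene) inverts C10 and comes back to the route at 27, replacing step 15.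

**Further compounds**
F1 | step 6 | 1-[(1S,2S,6S)-2-[dimethyl(phenyl)silyl]-6-(prop-1-en-2-yl)-6-(triethylsilyloxy)cyclohexyl]-2,2-bis(methylthio)ethan-1-ol (carbinol epimers) | C=C(C)[C@]1(O[Si](CC)(CC)CC)CCC[C@H]([Si](C)(C)c2ccccc2)[C@H]1C(O)C(SC)SC
F2 | step 6 | tert-butyldimethylsilyl ether of F1 | C=C(C)[C@]1(O[Si](CC)(CC)CC)CCC[C@H]([Si](C)(C)c2ccccc2)[C@H]1C(O[Si](C)(C)C(C)(C)C)C(SC)SC
F3 | step 6 | cis-fused (1R,5R,6S)-4-(tert-butyldimethylsilyloxy)-6-[dimethyl(phenyl)silyl]-1-methyl-3-(methylthio)hydroazulen-10-one (C3 and C4 epimers) | O=C1CCC[C@H]([Si](C)(C)c3ccccc3)[C@@H]2[C@@]1(C)CC(SC)C2O[Si](C)(C)C(C)(C)C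
F4 | step 6 | cis-fused (1R,5R,6S)-6-[dimethyl(phenyl)silyl]-4-hydroxy-1-methyl-3-(methylthio)hydroazulen-10-one (C3 and C4 epimers) | O=C1CCC[C@H]([Si](C)(C)c3ccccc3)[C@@H]2[C@@]1(C)CC(SC)C2O
F5 | step 8 | (1R,4S,5R,6S)-6-[dimethyl(phenyl)silyl]-4-hydroxy-1-methyl-4-(prop-1-en-2-yl)hydroazulen-10-one | O=C1CCC[C@H]([Si](C)(C)c3ccccc3)[C@@H]2[C@@]1(C)CC[C@@]2(O)C(C)=C
F6 | step 14 | (1R,4R,5S,6S,10S)-4,10-dihydroxy-4-isopropyl-1,8-dimethylhydroazul-8-en-6-yl 4-(tert-butyldimethylsilyloxy)benzoate | O[C@H]1C=C(C)C[C@H](OC(=O)c3ccc(O[Si](C)(C)C(C)(C)C)cc3)[C@@H]2[C@@]1(C)CC[C@@]2(O)C(C)C
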